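**Strategy**

Locants: oxolane O1, C2 (aryl), C3, C4, C5; C6 is the hydroxymethyl carbon on C3 and C7 the carbonyl carbon on C4. The route rests on the C3–C6 disconnection and exploits the cis chain C6–C3–C4–C7 on the C3–C4 edge of the oxolane ring, which is a masked 1,4-diol: C6 is delivered from the C7 oxygen through a temporary O–SiMe2–CH2 bridge. One 6-endo radical cyclisation onto C3=C4 of a (2S)-2-aryl-2,5-dihydrofuran forms C3–C6, closes a cis-fused oxasilinane and sets C3 and C4. The precursor is the (bromomethyl)dimethylsilyl ether of an aryl(dihydrofuranyl)carbinol whose phenols are benzyl ethers, stable to fluoride, peroxide and base and removable under neutral conditions.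

Key step: step 11

Assumption 1: the aryl Grignard addition in step 9 is expected to show no useful facial bias, so compounds 16 and 18–22 are carried as mixtures of C7 epimers (C7 left undefined in their SMILES); both epimers converge when C7 becomes the carbonyl carbon in step 13.

Assumption 2: the sense of the kinetic resolution in step 3 is taken from the usual Sharpless model, by which L-(+)-DIPT should epoxidise the (R)-carbinol faster and leave the (S)-carbinol.

**Route**

Step 1
Reactants: 1 syringaldehyde; 2 benzyl bromide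
Product: 3 4-(benzyloxy)-3,5-dimethoxybenzaldehyde
Conditions: BnBr, K2CO3, DMF, 60 °C
Reagents that add atoms: benzyl bromide, BrCc1ccccc1
Why: Williamson etherification, in which the phenoxide formed with K2CO3 displaces bromide and the aldehyde is left untouched.

Step 2
Reactants: 3 4-(benzyloxy)-3,5-dimethoxybenzaldehyde; 4 vinylmagnesium bromide
Product: 5 rac-1-[4-(benzyloxy)-3,5-dimethoxyphenyl]prop-2-en-1-ol
Conditions: CH2=CHMgBr, THF, −78 to 0 °C; aq. NH4Cl
Reagents that add atoms: vinylmagnesium bromide, C=C[Mg]Br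
Why: Grignard 1,2-addition to a non-enolisable aryl aldehyde, which forms the carbinol centre as a racemate that is resolved in step 3.

Step 3
Reactants: 5 rac-1-[4-(benzyloxy)-3,5-dimethoxyphenyl]prop-2-en-1-ol
Product: 6 (1S)-1-[4-(benzyloxy)-3,5-dimethoxyphenyl]prop-2-en-1-ol
Conditions: Ti(OiPr)4 (0.2 equiv), L-(+)-DIPT (0.24 equiv), t-BuOOH (0.6 equiv), 4 Å MS, CH2Cl2, −20 °C
Reagents that add atoms: none
Why: Sharpless kinetic resolution, in which the titanium tartrate complex should epoxidise the (R)-carbinol much faster, so that the unreacted alcohol is recovered as the (S)-enantiomer that becomes C2 of the target.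

Step 4
Reactants: 6 (1S)-1-[4-(benzyloxy)-3,5-dimethoxyphenyl]prop-2-en-1-ol; 7 methyl 2-(bromomethyl)acrylate
Product: 9 methyl 2-({[(1S)-1-[4-(benzyloxy)-3,5-dimethoxyphenyl]prop-2-en-1-yl]oxy}methyl)prop-2-enoate, via sodium alkoxide 8 (not isolated)
Conditions: NaH, THF, 0 °C; then 7, 0 °C to rt
Reagents that add atoms: methyl 2-(bromomethyl)acrylate, C=C(CBr)C(=O)OC
Why: Williamson O-allylation of the alkoxide with an activated allylic bromide (direct and SN2' displacement give the same ether), with the carbinol C–O bond and its configuration untouched.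

Step 5
Reactants: 9 methyl 2-({[(1S)-1-[4-(benzyloxy)-3,5-dimethoxyphenyl]prop-2-en-1-yl]oxy}methyl)prop-2-enoate
Product: 10 methyl (5S)-5-[4-(benzyloxy)-3,5-dimethoxyphenyl]-2,5-dihydrofuran-3-carboxylate
Conditions: second-generation Grubbs catalyst (H2IMes)(PCy3)Cl2Ru=CHPh (5 mol%), CH2Cl2, 40 °C
Reagents that add atoms: none
Why: Ring-closing metathesis between the vinyl group and the acrylate-type 1,1-disubstituted alkene closes the five-membered 2,5-dihydrofuran with loss of ethene, a closure well established for 2-(allyloxymethyl)acrylates, and the stereocentre is a spectator.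

Step 6
Reactants: 10 methyl (5S)-5-[4-(benzyloxy)-3,5-dimethoxyphenyl]-2,5-dihydrofuran-3-carboxylate
Product: 11 {(5S)-5-[4-(benzyloxy)-3,5-dimethoxyphenyl]-2,5-dihydrofuran-3-yl}methanol
Conditions: i-Bu2AlH (2.5 equiv), CH2Cl2, −78 °C; aq. potassium sodium tartrate
Reagents that add atoms: none
Why: 1,2-Reduction of the conjugated ester by the aluminium hydride gives the primary allylic alcohol without touching the alkene, the benzyl ether or the C2–H.

Step 7
Reactants: 11 {(5S)-5-[4-(benzyloxy)-3,5-dimethoxyphenyl]-2,5-dihydrofuran-3-yl}methanol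
Product: 12 (5S)-5-[4-(benzyloxy)-3,5-dimethoxyphenyl]-2,5-dihydrofuran-3-carbaldehyde
Conditions: Dess–Martin periodinane, NaHCO3, CH2Cl2, 0 °C to rt
Reagents that add atoms: none
Why: Dess–Martin oxidation of the primary allylic alcohol to the enal under buffered, non-basic conditions, which should avoid deprotonation of the doubly activated C2–H and aromatisation of the ring.

Step 8
Reactants: 13 4-bromo-2,6-dimethoxyphenol; 2 benzyl bromide
Product: 14 2-(benzyloxy)-5-bromo-1,3-dimethoxybenzene
Conditions: BnBr, K2CO3, DMF, 60 °C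
Reagents that add atoms: benzyl bromide, BrCc1ccccc1
Why: Williamson etherification of the phenoxide, as in step 1.

Step 9
Reactants: 14 2-(benzyloxy)-5-bromo-1,3-dimethoxybenzene; 12 (5S)-5-[4-(benzyloxy)-3,5-dimethoxyphenyl]-2,5-dihydrofuran-3-carbaldehyde
Product: 16 [4-(benzyloxy)-3,5-dimethoxyphenyl]{(5S)-5-[4-(benzyloxy)-3,5-dimethoxyphenyl]-2,5-dihydrofuran-3-yl}methanol (both C7 epimers), via arylmagnesium bromide 15 (not isolated)
Conditions: Mg, THF, reflux; then 12, THF, −78 °C; aq. NH4Cl
Reagents that add atoms: [4-(benzyloxy)-3,5-dimethoxyphenyl]magnesium bromide (from 14), COc1cc([Mg]Br)cc(OC)c1OCc1ccccc1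
Why: Magnesium insertion followed by Grignard 1,2-addition to the enal at low temperature forms the C7–aryl bond; the remote C2 centre gives no control, so C7 forms as both epimers, which is harmless because C7 ends as the carbonyl carbon.

Step 10
Reactants: 16 [4-(benzyloxy)-3,5-dimethoxyphenyl]{(5S)-5-[4-(benzyloxy)-3,5-dimethoxyphenyl]-2,5-dihydrofuran-3-yl}methanol; 17 (bromomethyl)chlorodimethylsilane
Product: 18 (bromomethyl)dimethylsilyl ether of 16: (2S)-2-aryl-2,5-dihydrofuran carrying on C4 the group C7H(aryl)–O–SiMe2–CH2Br, aryl = 4-(benzyloxy)-3,5-dimethoxyphenyl (both C7 epimers)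
Conditions: BrCH2SiMe2Cl, Et3N, DMAP (cat.), CH2Cl2, 0 °C
Reagents that add atoms: (bromomethyl)chlorodimethylsilane, C[Si](C)(Cl)CBr
Why: O-Silylation of the secondary alcohol under amine base, the Si–Cl bond reacting far faster than the C–Br bond, installs the one-carbon tether on the C7 oxygen.

Step 11
Reactants: 18 (bromomethyl)dimethylsilyl ether of 16
Product: 21 cis-fused oxolane–1,2-oxasilinane, (2S,3S,4R)-2-aryl-oxolane in which C3 carries C6H2 and C4 carries C7H(aryl)–O, C6 and the C7 oxygen being joined through SiMe2 (ring O–SiMe2–C6–C3–C4–C7; both C7 epimers), via silylmethyl radical 19 (not isolated), via C4 radical 20 (not isolated)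
Conditions: Bu3SnH (1.3 equiv, slow addition), AIBN (cat.), benzene (0.01 M), 80 °C
Reagents that add atoms: none
Why: Bu3Sn• abstracts bromine from the Si–CH2Br group, the α-silyl primary radical 19 adds to C3 of the C3=C4 bond, and the tertiary C4 radical 20 takes hydrogen from Bu3SnH and passes the chain on. The closest known reaction type is the silicon-tethered radical cyclisation of (bromomethyl)dimethylsilyl ethers of allylic alcohols that is followed by Tamao oxidation. The 1,2-oxasilinane ring closes in the 6-endo-trig mode, because 5-exo attack at the fully substituted C4 would build a spiro quaternary centre and is slower than attack at the hydrogen-bearing terminus C3, the regiochemistry established for such ethers when the proximal alkene carbon carries no hydrogen. C3 is controlled by the C2 aryl group, the radical adding to the ring face anti to it, and C4 is controlled by the tether and the new C3–C6 bond, hydrogen arriving on the opposite face so that the six-membered ring ends cis-fused and C6 and C7 stand cis to each other and trans to the aryl group. The step needs 6-endo regioselectivity, anti facial selectivity and cyclisation ahead of direct reduction; the substitution pattern of the alkene, the C2 aryl group and slow addition of the stannane at high dilution should secure these, and each C7 epimer can place its aryl group equatorially in one chair of the cis-fused ring.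

Step 12
Reactants: 21 cis-fused oxolane–1,2-oxasilinane
Product: 22 [4-(benzyloxy)-3,5-dimethoxyphenyl]{(3R,4R,5S)-5-[4-(benzyloxy)-3,5-dimethoxyphenyl]-4-(hydroxymethyl)oxolan-3-yl}methanol (both C7 epimers)
Conditions: 30% H2O2, KF, KHCO3, THF/MeOH, rt
Reagents that add atoms: hydrogen peroxide, OO
Why: Tamao–Kumada oxidation, in which fluoride-activated silicon takes up hydroperoxide, the C6 methylene migrates from silicon to oxygen and hydrolysis of both Si–O bonds frees the C6 and C7 hydroxyls without touching a stereocentre or the benzyl ethers.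

Step 13
Reactants: 22 [4-(benzyloxy)-3,5-dimethoxyphenyl]{(3R,4R,5S)-5-[4-(benzyloxy)-3,5-dimethoxyphenyl]-4-(hydroxymethyl)oxolan-3-yl}methanol
Product: 23 [4-(benzyloxy)-3,5-dimethoxyphenyl]{(3R,4R,5S)-5-[4-(benzyloxy)-3,5-dimethoxyphenyl]-4-(hydroxymethyl)oxolan-3-yl}methanone
Conditions: MnO2 (activated, excess), CH2Cl2, rt
Reagents that add atoms: none
Why: Chemoselective MnO2 oxidation of the benzylic secondary alcohol, in which both C7 epimers converge on one ketone, the unactivated primary C6 alcohol is left alone and the neutral medium should not epimerise the now enolisable C4.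

Step 14
Reactants: 23 [4-(benzyloxy)-3,5-dimethoxyphenyl]{(3R,4R,5S)-5-[4-(benzyloxy)-3,5-dimethoxyphenyl]-4-(hydroxymethyl)oxolan-3-yl}methanone
Product: 24 ciwujiatone, (4-hydroxy-3,5-dimethoxyphenyl)[(3R,4R,5S)-5-(4-hydroxy-3,5-dimethoxyphenyl)-4-(hydroxymethyl)oxolan-3-yl]methanone
Conditions: H2 (1 atm), 10% Pd/C, EtOAc, rt
Reagents that add atoms: none
Why: Palladium-catalysed hydrogenolysis should cleave the two aryl benzyl ethers much faster than the cyclic benzylic C2–O1 bond or the electron-rich aryl ketone, and its neutrality protects the β-alkoxy ketone from C4 epimerisation and from ring-opening by β-elimination.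

**Compound list**

1 | syringaldehyde (4-hydroxy-3,5-dimethoxybenzaldehyde) | COc1cc(C=O)cc(OC)c1O | starting material
2 | benzyl bromide | BrCc1ccccc1 | starting material
3 | 4-(benzyloxy)-3,5-dimethoxybenzaldehyde | COc1cc(C=O)cc(OC)c1OCc1ccccc1 | intermediate
4 | vinylmagnesium bromide | C=C[Mg]Br | starting material
5 | rac-1-[4-(benzyloxy)-3,5-dimethoxyphenyl]prop-2-en-1-ol | C=CC(O)c1cc(OC)c(OCc2ccccc2)c(OC)c1 | intermediate
6 | (1S)-1-[4-(benzyloxy)-3,5-dimethoxyphenyl]prop-2-en-1-ol | C=C[C@H](O)c1cc(OC)c(OCc2ccccc2)c(OC)c1 | intermediate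
7 | methyl 2-(bromomethyl)acrylate | C=C(CBr)C(=O)OC | starting material
8 | sodium (1S)-1-[4-(benzyloxy)-3,5-dimethoxyphenyl]prop-2-en-1-olate (not isolated) | C=C[C@H]([O-])c1cc(OC)c(OCc2ccccc2)c(OC)c1.[Na+] | intermediate
9 | methyl 2-({[(1S)-1-[4-(benzyloxy)-3,5-dimethoxyphenyl]prop-2-en-1-yl]oxy}methyl)prop-2-enoate | C=C[C@H](OCC(=C)C(=O)OC)c1cc(OC)c(OCc2ccccc2)c(OC)c1 | intermediate
10 | methyl (5S)-5-[4-(benzyloxy)-3,5-dimethoxyphenyl]-2,5-dihydrofuran-3-carboxylate | COc1cc(cc(OC)c1OCc1ccccc1)[C@H]1OCC(=C1)C(=O)OC | intermediate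
11 | {(5S)-5-[4-(benzyloxy)-3,5-dimethoxyphenyl]-2,5-dihydrofuran-3-yl}methanol | COc1cc(cc(OC)c1OCc1ccccc1)[C@H]1OCC(=C1)CO | intermediate
12 | (5S)-5-[4-(benzyloxy)-3,5-dimethoxyphenyl]-2,5-dihydrofuran-3-carbaldehyde | COc1cc(cc(OC)c1OCc1ccccc1)[C@H]1OCC(=C1)C=O | intermediate
13 | 4-bromo-2,6-dimethoxyphenol | COc1cc(Br)cc(OC)c1O | starting material
14 | 2-(benzyloxy)-5-bromo-1,3-dimethoxybenzene | COc1cc(Br)cc(OC)c1OCc1ccccc1 | intermediate
15 | [4-(benzyloxy)-3,5-dimethoxyphenyl]magnesium bromide (not isolated) | COc1cc([Mg]Br)cc(OC)c1OCc1ccccc1 | intermediate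
16 | [4-(benzyloxy)-3,5-dimethoxyphenyl]{(5S)-5-[4-(benzyloxy)-3,5-dimethoxyphenyl]-2,5-dihydrofuran-3-yl}methanol, both C7 epimers | COc1cc(cc(OC)c1OCc1ccccc1)[C@H]1OCC(=C1)C(O)c1cc(OC)c(OCc2ccccc2)c(OC)c1 | intermediate
17 | (bromomethyl)chlorodimethylsilane | C[Si](C)(Cl)CBr | starting material
18 | (bromomethyl)dimethylsilyl ether of 16 (C2 S, both C7 epimers) | COc1cc(cc(OC)c1OCc1ccccc1)[C@H]1OCC(=C1)C(O[Si](C)(C)CBr)c1cc(OC)c(OCc2ccccc2)c(OC)c1 | intermediate
19 | silylmethyl radical from 18, Si–CH2• (not isolated) | COc1cc(cc(OC)c1OCc1ccccc1)[C@H]1OCC(=C1)C(O[Si](C)(C)[CH2])c1cc(OC)c(OCc2ccccc2)c(OC)c1 | intermediate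
20 | cyclised tertiary radical at C4, C3–C6 bond formed, (2S,3S) (not isolated) | COc1cc(cc(OC)c1OCc1ccccc1)[C@H]1OC[C]2C(c3cc(OC)c(OCc4ccccc4)c(OC)c3)O[Si](C)(C)C[C@H]12 | intermediate
21 | cis-fused oxolane–1,2-oxasilinane, (2S,3S,4R), ring O–SiMe2–C6H2–C3–C4–C7H(aryl), both C7 epimers | COc1cc(cc(OC)c1OCc1ccccc1)[C@H]1OC[C@@H]2C(c3cc(OC)c(OCc4ccccc4)c(OC)c3)O[Si](C)(C)C[C@H]12 | intermediate
22 | [4-(benzyloxy)-3,5-dimethoxyphenyl]{(3R,4R,5S)-5-[4-(benzyloxy)-3,5-dimethoxyphenyl]-4-(hydroxymethyl)oxolan-3-yl}methanol, both C7 epimers | COc1cc(C(O)[C@H]2CO[C@H](c3cc(OC)c(OCc4ccccc4)c(OC)c3)[C@H]2CO)cc(OC)c1OCc1ccccc1 | intermediate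
23 | [4-(benzyloxy)-3,5-dimethoxyphenyl]{(3R,4R,5S)-5-[4-(benzyloxy)-3,5-dimethoxyphenyl]-4-(hydroxymethyl)oxolan-3-yl}methanone | COc1cc(C(=O)[C@H]2CO[C@H](c3cc(OC)c(OCc4ccccc4)c(OC)c3)[C@H]2CO)cc(OC)c1OCc1ccccc1 | intermediate
24 | ciwujiatone, (4-hydroxy-3,5-dimethoxyphenyl)[(3R,4R,5S)-5-(4-hydroxy-3,5-dimethoxyphenyl)-4-(hydroxymethyl)oxolan-3-yl]methanone | COc1cc(C(=O)[C@H]2CO[C@H](c3cc(OC)c(O)c(OC)c3)[C@H]2CO)cc(OC)c1O | target

**Step count**

Total step count: 14. Longest linear sequence: 13 steps (steps 1–7 and 9–14); step 8 is a one-step side branch.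

**Steps most likely to fail**

Step 11. The silylmethyl radical may be reduced before it cyclises, 5-exo closure may compete with 6-endo closure, or facial selectivity may erode for the C7 epimer that is less well matched to attack anti to the C2 aryl group. The fallback sets out from 16 and comes back to the route at 23, introducing C6 as an intermolecular silylmethyl nucleophile instead of a tethered radical. Carbinol 16 is oxidised with MnO2 (CH2Cl2, rt) to the enone [4-(benzyloxy)-3,5-dimethoxyphenyl]{(5S)-5-[4-(benzyloxy)-3,5-dimethoxyphenyl]-2,5-dihydrofuran-3-yl}methanone F1. Copper-catalysed conjugate addition of (isopropoxydimethylsilyl)methylmagnesium chloride (CuI cat., THF, −78 °C) should occur at C3 anti to the C2 aryl group. Protonation of the enolate at −78 °C (AcOH) on the face away from the new C3 substituent should then give the cis ketone [4-(benzyloxy)-3,5-dimethoxyphenyl]{(3R,4S,5S)-5-[4-(benzyloxy)-3,5-dimethoxyphenyl]-4-[(isopropoxydimethylsilyl)methyl]oxolan-3-yl}methanone F2. Tamao oxidation of the C–Si bond (H2O2, KF, KHCO3, THF/MeOH, 0 °C) then gives 23. The price is that C4 is set by kinetic protonation instead of by the tether.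

Step 4. The alkoxide may polymerise or transesterify the acrylate, or the alkylation may stall at low conversion. The fallback sets out from 6 and comes back to the route at 16, bypassing steps 4 to 9 and taking the second aryl group from aldehyde 3. Alcohol 6 is O-alkylated with 2,3-dibromopropene (NaH, THF, 0 °C to rt) to give 2-(benzyloxy)-5-{(1S)-1-[(2-bromoprop-2-en-1-yl)oxy]prop-2-en-1-yl}-1,3-dimethoxybenzene F3. Bromine–lithium exchange (t-BuLi, Et2O, −78 °C) and addition of the vinyllithium to aldehyde 3 give the dienol 1-[4-(benzyloxy)-3,5-dimethoxyphenyl]-2-({[(1S)-1-[4-(benzyloxy)-3,5-dimethoxyphenyl]prop-2-en-1-yl]oxy}methyl)prop-2-en-1-ol F4. Ring-closing metathesis (second-generation Grubbs catalyst, CH2Cl2, 40 °C) then gives 16.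

Step 14. Over-reduction may set in, either hydrogenolysis of the benzylic C2–O1 bond once the phenol is free or reduction of the aryl ketone. The fallback sets out from 23 and goes directly to 24 by a non-reductive Lewis-acid dealkylation: BCl3 with pentamethylbenzene as benzyl-cation scavenger (CH2Cl2, −78 °C). This fallback makes no new compound (F0).

**Further compounds**

F1 | step 11 | [4-(benzyloxy)-3,5-dimethoxyphenyl]{(5S)-5-[4-(benzyloxy)-3,5-dimethoxyphenyl]-2,5-dihydrofuran-3-yl}methanone | COc1cc(cc(OC)c1OCc1ccccc1)[C@H]1OCC(=C1)C(=O)c1cc(OC)c(OCc2ccccc2)c(OC)c1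
F2 | step 11 | [4-(benzyloxy)-3,5-dimethoxyphenyl]{(3R,4S,5S)-5-[4-(benzyloxy)-3,5-dimethoxyphenyl]-4-[(isopropoxydimethylsilyl)methyl]oxolan-3-yl}methanone | COc1cc(C(=O)[C@H]2CO[C@H](c3cc(OC)c(OCc4ccccc4)c(OC)c3)[C@H]2C[Si](C)(C)OC(C)C)cc(OC)c1OCc1ccccc1
F3 | step 4 | 2-(benzyloxy)-5-{(1S)-1-[(2-bromoprop-2-en-1-yl)oxy]prop-2-en-1-yl}-1,3-dimethoxybenzene | C=C[C@H](OCC(Br)=C)c1cc(OC)c(OCc2ccccc2)c(OC)c1
F4 | step 4 | 1-[4-(benzyloxy)-3,5-dimethoxyphenyl]-2-({[(1S)-1-[4-(benzyloxy)-3,5-dimethoxyphenyl]prop-2-en-1-yl]oxy}methyl)prop-2-en-1-ol, both carbinol epimers | C=C[C@H](OCC(=C)C(O)c1cc(OC)c(OCc2ccccc2)c(OC)c1)c1cc(OC)c(OCc2ccccc2)c(OC)c1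
F0 | step 14 | none | none
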